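**Retrosynthetic overview**
- The C5 methyl ether is disconnected first. This leads back to 3-hexadecyl-2,5-dihydroxy-1,4-benzoquinone and methanol, joined by selective etherification of the unhindered vinylogous acid.
- The key C3–C1' bond is disconnected next. This gives 2,5-dihydroxy-1,4-benzoquinone and hexadecanal, joined by a proline-catalysed Knoevenagel-type aldol (Mannich-type) condensation. The resulting quinone methide is reduced in the same flask by a Hantzsch ester.
- Hexadecanal comes from 1-hexadecanol by oxidation just before use.
- Rings: the only ring, the six-membered quinone, is bought intact with 2,5-dihydroxy-1,4-benzoquinone, so no ring is formed in the route.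

Assumption: the target has no stereocentre and no stereogenic double bond, so it is achiral and needs no stereocontrol. The side chain is read as unbranched C16 (n-hexadecyl).

**Step 1**
Reactants: 1 1-hexadecanol (cetyl alcohol)
Product: 2 hexadecanal
Conditions: TEMPO (2,2,6,6-tetramethylpiperidin-1-oxyl, 10 mol %), PhI(OAc)2 (1.1 equiv), dry CH2Cl2, 25 °C, 3 h; short silica plug, used the same day
Reagents that add atoms: none
Why: The oxoammonium-mediated alcohol oxidation (TEMPO/PhI(OAc)2, Piancatelli–Margarita conditions) in water-free CH2Cl2 forms no aldehyde hydrate and so stops at the aldehyde, and prompt use avoids trimerisation.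

**Step 2**
Reactants: 2 hexadecanal; 3 2,5-dihydroxy-1,4-benzoquinone
Product: 5 3-hexadecyl-2,5-dihydroxy-1,4-benzoquinone, via hexadecylidene quinone methide 4 (not isolated)
Conditions: 3 (2 equiv), L-proline (20 mol %), Hantzsch ester (diethyl 2,6-dimethyl-1,4-dihydropyridine-3,5-dicarboxylate, 1.2 equiv), CH2Cl2/EtOH 4:1, 25 °C, 2 added over 2 h, then 12 h; filter off excess 3, wash with 1 M HCl, recrystallise from EtOH
Reagents that add atoms: none
Why: Proline turns 2 into an iminium ion that the enolic C3 of the vinylogous acid 3 attacks (Knoevenagel-type aldol/Mannich condensation), loss of proline gives the electrophilic quinone methide 4, and hydride transfer from the Hantzsch ester reduces it at once (three-component reductive alkylation), with no stereocentre formed.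

**Step 3**
Reactants: 5 3-hexadecyl-2,5-dihydroxy-1,4-benzoquinone
Product: 6 3-hexadecyl-2-hydroxy-5-methoxy-1,4-benzoquinone (target)
Conditions: MeOH (solvent), conc. H2SO4 (cat., 0.1 equiv), 65 °C, 3–5 h (TLC control); cool, collect crystals, recrystallise from MeOH
Reagents that add atoms: methanol, CO
Why: In this Fischer-type etherification of a vinylogous carboxylic acid (acid-catalysed addition–elimination of methanol), the C5 hydroxyl next to the ring CH reacts as easily as in 3, while the C2 hydroxyl flanked by the hexadecyl chain is sterically blocked (as in 3-alkyl-2-hydroxynaphthoquinones), so only the 5-methyl ether forms and no stereocentre is involved.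

**Compound list**
1 | 1-hexadecanol (cetyl alcohol) | CCCCCCCCCCCCCCCCO | starting material
2 | hexadecanal | CCCCCCCCCCCCCCCC=O | intermediate
3 | 2,5-dihydroxy-1,4-benzoquinone | O=C1C=C(O)C(=O)C=C1O | starting material
4 | 3-hexadecylidene-5-hydroxycyclohex-5-ene-1,2,4-trione (transient quinone methide; alkene geometry undefined and lost on reduction) | CCCCCCCCCCCCCCCC=C1C(=O)C(=O)C=C(O)C1=O | intermediate
5 | 3-hexadecyl-2,5-dihydroxy-1,4-benzoquinone | CCCCCCCCCCCCCCCCC1=C(O)C(=O)C=C(O)C1=O | intermediate
6 | 3-hexadecyl-2-hydroxy-5-methoxy-1,4-benzoquinone | CCCCCCCCCCCCCCCCC1=C(O)C(=O)C=C(OC)C1=O | target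

**Total step count:** 3
**Longest linear sequence:** 3 (1 → 2 → 5 → 6)

**Steps most likely to fail**

**Step 2 (highest risk).**
- Risks: a second alkylation at C6 of 5, Michael capture of 4 by another molecule of 3, and the low solubility of 3.
- The fallback replaces the condensation by an aryllithium alkylation. It sets out from 1 and comes back at 5.
- Compound 1 is heated with 48 % aq. HBr/H2SO4 to give 1-bromohexadecane F1.
- Commercial 1,2,4,5-tetramethoxybenzene is deprotonated with n-BuLi/TMEDA in THF at 0 °C to 2,3,5,6-tetramethoxyphenyllithium F2.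
- The bromide alkylates this aryllithium to give 3-hexadecyl-1,2,4,5-tetramethoxybenzene F3.
- Oxidative demethylation with (NH4)2Ce(NO3)6 in MeCN/H2O at 0 °C gives 3-hexadecyl-2,5-dimethoxy-1,4-benzoquinone F4.
- Hydrolysis of both vinylogous esters with NaOH in aq. EtOH at reflux, followed by HCl, delivers 5.

**Step 3.**
- Risks: incomplete conversion, some dimethyl ether, or an inseparable regioisomer.
- The fallback places the methyl ether before the C–C bond is made, so that only one enolic carbon is left. It sets out from 3 and comes back at 6.
- Compound 3 in MeOH/H2SO4 at reflux gives sparingly soluble 2,5-dimethoxy-1,4-benzoquinone F5.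
- One equivalent of KOH in aq. dioxane at 0–25 °C, then HCl, cleaves a single ether to give 2-hydroxy-5-methoxy-1,4-benzoquinone F6. The hydroxyquinone anion formed first resists further attack.
- The reductive alkylation conditions of step 2, applied to this compound and 2 (1:1), pass through 3-hexadecylidene-5-methoxycyclohex-5-ene-1,2,4-trione F7 and give 6 directly.

**Step 1.**
- Risks: over-oxidation, formation of hexadecyl hexadecanoate, or trimerisation of the aldehyde.
- The fallback reaches the aldehyde by reduction from the acid level instead of by partial oxidation. It sets out from 1 and comes back at 2.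
- Compound 1 is oxidised fully with TEMPO (cat.)/NaOCl (cat.)/NaClO2 in MeCN/phosphate buffer to hexadecanoic acid F8, which can also be bought.
- Coupling with MeNH(OMe)·HCl, EDC·HCl and Et3N in CH2Cl2 gives N-methoxy-N-methylhexadecanamide F9.
- Reduction with DIBAL-H in THF at −78 °C forms a stable chelate that releases 2 only on aqueous work-up.

**Further compounds**
F1 | step 2 | 1-bromohexadecane | CCCCCCCCCCCCCCCCBr
F2 | step 2 | 2,3,5,6-tetramethoxyphenyllithium | [Li]c1c(OC)c(OC)cc(OC)c1OC
F3 | step 2 | 3-hexadecyl-1,2,4,5-tetramethoxybenzene | CCCCCCCCCCCCCCCCc1c(OC)c(OC)cc(OC)c1OC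
F4 | step 2 | 3-hexadecyl-2,5-dimethoxy-1,4-benzoquinone | CCCCCCCCCCCCCCCCC1=C(OC)C(=O)C=C(OC)C1=O
F5 | step 3 | 2,5-dimethoxy-1,4-benzoquinone | COC1=CC(=O)C(OC)=CC1=O
F6 | step 3 | 2-hydroxy-5-methoxy-1,4-benzoquinone | COC1=CC(=O)C(O)=CC1=O
F7 | step 3 | 3-hexadecylidene-5-methoxycyclohex-5-ene-1,2,4-trione | CCCCCCCCCCCCCCCC=C1C(=O)C(=O)C=C(OC)C1=O
F8 | step 1 | hexadecanoic acid | CCCCCCCCCCCCCCCC(=O)O
F9 | step 1 | N-methoxy-N-methylhexadecanamide | CCCCCCCCCCCCCCCC(=O)N(C)OC
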